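Numbering: C1 ester carbon, C2, C3–C6 dioxane carbons (O–O bridges C3 and C6), C7–C9, C10 (=CH2), C11–C12, C13 carbinol, C14 (=CH2), C15–C17, C18 (CMe2). The retrosynthesis cuts C9–C10, C13–C14, both peroxide C–O bonds (C6–O, C3–O) and C2–C3.
Enabling feature: in the cyclohexane ring the tertiary carbinol C13 is bonded directly to C14, which carries the exocyclic methylene. This is the pattern formed when a ketone carbon is joined reductively to the internal carbon of a terminal alkyne. C15–C17 and quaternary C18 are the tether.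
Fragment A (steps 1–8): the acyclic alkynone is assembled, the carbocycle is closed at C13–C14, and the side-chain methyl ketone becomes the C10 enol triflate.
Fragment B (steps 9–19): linalool supplies C3–C8 and the C6 methyl, crotylboration adds C1, C2 and the C2 methyl, and H2O2 is inserted by two invertive displacements that close the 1,2-dioxane second.
Union and end (steps 20–23): a B-alkyl Suzuki–Miyaura coupling forms C9–C10, and C1 is oxidised to the methyl ester last, so the base-labile β-peroxy ester exists only at the end.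
Stereochemistry: C13 comes from the P-stereogenic ligand on nickel, C6 from (R)-linalool with one inversion, and C2/C3 from an anti-crotylboration with C3 inverted on ring closure.

Key step: step 6

Assumption: (S)-AntPhos is taken as the ligand antipode that gives the (R)-carbinol (the mirror-image ligand is used if a pilot run shows the opposite sense), and commercial (R)-(−)-linalool is taken as enantiomerically pure.

Step 1
Reactants: 1 5-chloropent-1-yne
Product: 2 5-iodopent-1-yne
Conditions: NaI, acetone, reflux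
Reagents that add atoms: sodium iodide, [Na+].[I-]
Why: Finkelstein halide exchange, driven by precipitation of NaCl, should give the more reactive primary iodide for the enolate alkylation.

Step 2
Reactants: 3 methyl isobutyrate; 2 5-iodopent-1-yne
Product: 5 methyl 2,2-dimethylhept-6-ynoate, via lithium enolate 4 (not isolated)
Conditions: LiN(i-Pr)2, THF, −78 °C; then 2, DMPU, −78 °C → rt
Reagents that add atoms: none
Why: SN2 alkylation of the ester enolate by a primary iodide builds quaternary C18, and the enolate is too weak a base to be consumed appreciably by the alkyl-acetylene C–H.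

Step 3
Reactants: 5 methyl 2,2-dimethylhept-6-ynoate
Product: 6 2,2-dimethylhept-6-ynal
Conditions: i-Bu2AlH (1.1 equiv), CH2Cl2, −78 °C; H2O work-up
Reagents that add atoms: none
Why: Partial ester reduction should stop at the aldehyde because the crowded aluminium hemiacetal persists at −78 °C and collapses only on work-up, while the alkyne is not hydroaluminated at this temperature.

Step 4
Reactants: 7 2-(2-bromoethyl)-2-methyl-1,3-dioxolane; 6 2,2-dimethylhept-6-ynal
Product: 9 4,4-dimethyl-1-(2-methyl-1,3-dioxolan-2-yl)non-8-yn-3-ol (racemic), via Grignard reagent 8 (not isolated)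
Conditions: Mg, THF, 20–25 °C; then 6 (0.45 equiv relative to 8), 0 °C; H2O work-up
Reagents that add atoms: none
Why: Grignard addition to a non-enolisable aldehyde attaches C10–C12 with the future methylene carbon; the excess reagent covers the acetylenic proton, and the carbinol centre is erased in the next step.

Step 5
Reactants: 9 4,4-dimethyl-1-(2-methyl-1,3-dioxolan-2-yl)non-8-yn-3-ol
Product: 10 4,4-dimethyl-1-(2-methyl-1,3-dioxolan-2-yl)non-8-yn-3-one
Conditions: Dess–Martin periodinane, NaHCO3, CH2Cl2, 0 °C → rt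
Reagents that add atoms: none
Why: Dess–Martin oxidation converts even a neopentyl carbinol into the ketone under buffered conditions that spare the ketal and the alkyne.

Step 6
Reactants: 10 4,4-dimethyl-1-(2-methyl-1,3-dioxolan-2-yl)non-8-yn-3-one; 11 triethylsilane
Product: 12 triethyl({(1R)-2,2-dimethyl-6-methylidene-1-[2-(2-methyl-1,3-dioxolan-2-yl)ethyl]cyclohexyl}oxy)silane
Conditions: Ni(cod)2 (10 mol %), (S)-AntPhos [(S)-4-(anthracen-9-yl)-3-tert-butyl-2,3-dihydro-1,3-benzoxaphosphole] (12 mol %), 11 (3 equiv), 1,4-dioxane, 25–40 °C, 10 added by syringe pump over several hours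
Reagents that add atoms: none
Why: Proposed new method: a zerovalent nickel centre carrying one bulky phosphine takes up the alkyne and the C13 carbonyl side by side and joins C14 to C13, giving a five-membered nickelacycle with Ni–O and Ni–C(sp2) bonds; the silane then exchanges across Ni–O (Si–O formed, Ni–H left) and the vinyl–Ni–H unit collapses by reductive elimination to 12. The closest known reaction type is the nickel/chiral monophosphine-catalysed enantioselective reductive cyclisation of alkynones with silanes, shown for internal alkynes and less crowded ketones, so the untested element is a terminal alkyne paired with a tert-alkyl ketone in an all-carbon tether. The cyclohexane closes in a formal 6-exo-dig mode, the only regiochemistry the C15–C18 tether allows, and syn addition puts the silane hydrogen on the former terminal carbon, which becomes the exocyclic methylene. C13 is set by the ligand, which has to distinguish the quaternary C18 flank of the carbonyl from the C12 methylene flank, a strong steric bias. The step needs cyclisation to outrun alkyne oligomerisation and hydrosilylation; the gem-dimethyl group (Thorpe–Ingold folding) and the low stationary alkyne concentration from slow addition should secure this, while the ketal is inert.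

Step 7
Reactants: 12 triethyl({(1R)-2,2-dimethyl-6-methylidene-1-[2-(2-methyl-1,3-dioxolan-2-yl)ethyl]cyclohexyl}oxy)silane
Product: 13 4-[(1R)-2,2-dimethyl-6-methylidene-1-(triethylsilyloxy)cyclohexyl]butan-2-one
Conditions: PPTS (20 mol %), acetone/H2O, 45 °C
Reagents that add atoms: water, O
Why: Mild acid-catalysed ketal hydrolysis frees the methyl ketone under conditions that the crowded tertiary silyl ether and the allylic C13–O bond should survive.

Step 8
Reactants: 13 4-[(1R)-2,2-dimethyl-6-methylidene-1-(triethylsilyloxy)cyclohexyl]butan-2-one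
Product: 15 4-[(1R)-2,2-dimethyl-6-methylidene-1-(triethylsilyloxy)cyclohexyl]but-1-en-2-yl trifluoromethanesulfonate, via lithium enolate 14 (not isolated)
Conditions: LiN(i-Pr)2, THF, −78 °C; then N-(5-chloropyridin-2-yl)bis(trifluoromethanesulfonimide), −78 → −20 °C
Reagents that add atoms: N-(5-chloropyridin-2-yl)bis(trifluoromethanesulfonimide), FC(F)(F)S(=O)(=O)N(c1ccc(Cl)cn1)S(=O)(=O)C(F)(F)F
Why: Kinetic deprotonation at the methyl group followed by O-sulfonylation (enol triflate formation) should give the 1,1-disubstituted alkenyl triflate that holds C10 and its methylene.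

Step 9
Reactants: 16 (R)-(−)-linalool
Product: 18 (3R)-3,7-dimethyloct-6-ene-1,3-diol, via B-alkyl-9-BBN 17 (not isolated)
Conditions: 9-BBN (2.2 equiv), THF, 0 °C → rt; then NaOH, H2O2, 0 °C
Reagents that add atoms: hydrogen peroxide, OO
Why: Hydroboration–oxidation with 9-BBN takes the monosubstituted vinyl group much faster than the trisubstituted alkene and leaves the chiral-pool centre (future C6) untouched.

Step 10
Reactants: 18 (3R)-3,7-dimethyloct-6-ene-1,3-diol
Product: 20 (2R)-2-methyl-2-(4-methylpent-3-en-1-yl)oxetane, via primary tosylate 19 (not isolated)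
Conditions: n-BuLi (1 equiv), THF, 0 °C; TsCl (1 equiv); then n-BuLi (1 equiv), 0 → 60 °C
Reagents that add atoms: none
Why: Selective sulfonylation of the primary alkoxide and Williamson-type 4-exo-tet closure by the tertiary alkoxide give the oxetane with retention, since the C6–O bond is never broken.

Step 11
Reactants: 20 (2R)-2-methyl-2-(4-methylpent-3-en-1-yl)oxetane
Product: 22 3-[(2R)-2-methyloxetan-2-yl]propanal, via ozonide 21 (not isolated)
Conditions: O3, CH2Cl2, −78 °C; then Me2S, −78 °C → rt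
Reagents that add atoms: ozone, [O-][O+]=O
Why: Ozonolysis with reductive work-up cleaves the only alkene and uncovers C3 as an aldehyde, and the oxetane is inert to ozone.

Step 12
Reactants: 22 3-[(2R)-2-methyloxetan-2-yl]propanal
Product: 24 (3S,4R)-3-methyl-6-[(2R)-2-methyloxetan-2-yl]hex-1-en-4-ol, via dialkylborinate 23 (not isolated)
Conditions: trans-2-butene, n-BuLi, KOt-Bu, THF, −78 → −45 °C; (−)-Ipc2BOMe, −78 °C; BF3·OEt2 (1.0 equiv); then 22, −78 °C; NaOH, H2O2, rt
Reagents that add atoms: (E)-crotyldiisopinocampheylborane of the (+)-α-pinene series (made in the flask from trans-but-2-ene), C/C=C/CB([C@@H]1C[C@@H]2C[C@H]([C@H]1C)C2(C)C)[C@@H]1C[C@@H]2C[C@H]([C@H]1C)C2(C)C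
Why: Brown crotylboration proceeds through a closed Zimmerman–Traxler chair in which the E-crotyl geometry gives the anti C2/C3 pair and the isopinocampheyl groups select the aldehyde face, setting C3 as R and C2 as S at this stage.

Step 13
Reactants: 24 (3S,4R)-3-methyl-6-[(2R)-2-methyloxetan-2-yl]hex-1-en-4-ol
Product: 26 (2S,3R)-2-methyl-5-[(2R)-2-methyloxetan-2-yl]pentane-1,3-diol, via hydroxy aldehyde 25 (not isolated)
Conditions: O3, CH2Cl2/MeOH, −78 °C; then NaBH4, −78 → 0 °C
Reagents that add atoms: ozone, [O-][O+]=O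
Why: Ozonolysis with borohydride work-up trims the vinyl group to the C1 hydroxymethyl group and reduces the epimerisable aldehyde as soon as it forms.

Step 14
Reactants: 26 (2S,3R)-2-methyl-5-[(2R)-2-methyloxetan-2-yl]pentane-1,3-diol
Product: 27 (2S,3R)-1-[(tert-butyldiphenylsilyl)oxy]-2-methyl-5-[(2R)-2-methyloxetan-2-yl]pentan-3-ol
Conditions: TBDPSCl (1.05 equiv), imidazole, CH2Cl2, 0 °C
Reagents that add atoms: tert-butyl(chloro)diphenylsilane, CC(C)(C)[Si](Cl)(c1ccccc1)c1ccccc1
Why: Silylation with a bulky chlorosilane selects the primary C1 hydroxyl over the branched secondary one and installs an acid-tolerant mask for the later peroxide chemistry.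

Step 15
Reactants: 27 (2S,3R)-1-[(tert-butyldiphenylsilyl)oxy]-2-methyl-5-[(2R)-2-methyloxetan-2-yl]pentan-3-ol
Product: 28 (2S,3R)-1-[(tert-butyldiphenylsilyl)oxy]-2-methyl-5-[(2R)-2-methyloxetan-2-yl]pentan-3-yl methanesulfonate
Conditions: MsCl, Et3N, CH2Cl2, 0 °C
Reagents that add atoms: methanesulfonyl chloride, CS(=O)(=O)Cl
Why: Mesylation activates the C3 oxygen with retention, and with C1 held at the alcohol level there is no acidic C2–H that could trigger elimination.

Step 16
Reactants: 28 (2S,3R)-1-[(tert-butyldiphenylsilyl)oxy]-2-methyl-5-[(2R)-2-methyloxetan-2-yl]pentan-3-yl methanesulfonate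
Product: 29 (2S,3R,6S)-1-[(tert-butyldiphenylsilyl)oxy]-6-hydroperoxy-8-hydroxy-2,6-dimethyloctan-3-yl methanesulfonate
Conditions: anhydrous H2O2 in Et2O (10 equiv), Me3SiOTf (15 mol %), −78 → 0 °C
Reagents that add atoms: hydrogen peroxide, OO
Why: Lewis-acid-catalysed perhydrolysis of a 2,2-dialkyloxetane lets H2O2 attack the tertiary carbon from the side opposite the activated ring oxygen, so C6 should be inverted to the arrangement of the target while C8 is released as an alcohol.

Step 17
Reactants: 29 (2S,3R,6S)-1-[(tert-butyldiphenylsilyl)oxy]-6-hydroperoxy-8-hydroxy-2,6-dimethyloctan-3-yl methanesulfonate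
Product: 30 2-[(3S,6S)-6-{(2S)-1-[(tert-butyldiphenylsilyl)oxy]propan-2-yl}-3-methyl-1,2-dioxan-3-yl]ethan-1-ol
Conditions: KOt-Bu (1.05 equiv), 18-crown-6, THF, 0 °C → rt
Reagents that add atoms: none
Why: Intramolecular alkylation of the hydroperoxide anion (6-exo-tet SN2) closes the 1,2-dioxane and inverts C3, turning the anti C2/C3 pair into the syn pair of the target, with the C3 side chain cis to the C6 methyl.

Step 18
Reactants: 30 2-[(3S,6S)-6-{(2S)-1-[(tert-butyldiphenylsilyl)oxy]propan-2-yl}-3-methyl-1,2-dioxan-3-yl]ethan-1-ol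
Product: 31 2-[(3S,6S)-6-{(2S)-1-[(tert-butyldiphenylsilyl)oxy]propan-2-yl}-3-methyl-1,2-dioxan-3-yl]acetaldehyde
Conditions: Dess–Martin periodinane, NaHCO3, CH2Cl2, 0 °C
Reagents that add atoms: none
Why: Dess–Martin oxidation gives the C8 aldehyde under non-basic conditions, so the β-peroxy aldehyde should not ring-open by elimination.

Step 19
Reactants: 31 2-[(3S,6S)-6-{(2S)-1-[(tert-butyldiphenylsilyl)oxy]propan-2-yl}-3-methyl-1,2-dioxan-3-yl]acetaldehyde
Product: 32 tert-butyl{(2S)-2-[(3S,6S)-6-methyl-6-(prop-2-en-1-yl)-1,2-dioxan-3-yl]propoxy}diphenylsilane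
Conditions: MePPh3Br, KN(SiMe3)2, THF, 0 °C; then 31, −78 → 0 °C
Reagents that add atoms: methyltriphenylphosphonium bromide, C[P+](c1ccccc1)(c1ccccc1)c1ccccc1.[Br-]
Why: Wittig methylenation adds C9, since addition of the ylide to an unhindered aldehyde at low temperature is faster than enolisation and dialkyl peroxides are known to tolerate phosphorus ylides.

Step 20
Reactants: 32 tert-butyl{(2S)-2-[(3S,6S)-6-methyl-6-(prop-2-en-1-yl)-1,2-dioxan-3-yl]propoxy}diphenylsilane; 15 4-[(1R)-2,2-dimethyl-6-methylidene-1-(triethylsilyloxy)cyclohexyl]but-1-en-2-yl trifluoromethanesulfonate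
Product: 34 tert-butyl{(2S)-2-[(3S,6R)-6-{6-[(1R)-2,2-dimethyl-6-methylidene-1-(triethylsilyloxy)cyclohexyl]-4-methylidenehexyl}-6-methyl-1,2-dioxan-3-yl]propoxy}diphenylsilane, via B-alkyl-9-BBN 33 (not isolated)
Conditions: 9-BBN (1.3 equiv), THF, 0 °C → rt; then 15, Pd(dppf)Cl2 (5 mol %), AsPh3 (5 mol %), Cs2CO3, DMF/H2O, rt
Reagents that add atoms: none
Why: In this B-alkyl Suzuki–Miyaura coupling, anti-Markovnikov hydroboration places boron on C9 and the borate hands this primary alkyl group to the alkenylpalladium species from 15, forming C9–C10 at room temperature while no ester is yet present for base to attack.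

Step 21
Reactants: 34 tert-butyl{(2S)-2-[(3S,6R)-6-{6-[(1R)-2,2-dimethyl-6-methylidene-1-(triethylsilyloxy)cyclohexyl]-4-methylidenehexyl}-6-methyl-1,2-dioxan-3-yl]propoxy}diphenylsilane
Product: 35 (2S)-2-[(3S,6R)-6-{6-[(1R)-1-hydroxy-2,2-dimethyl-6-methylidenecyclohexyl]-4-methylidenehexyl}-6-methyl-1,2-dioxan-3-yl]propan-1-ol
Conditions: Bu4NF (3 equiv), THF, 0 °C → rt; H2O work-up
Reagents that add atoms: none
Why: Fluoride-induced desilylation removes both silyl ethers in one operation, and the saturated dialkyl peroxide and the alkenes do not react with fluoride.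

Step 22
Reactants: 35 (2S)-2-[(3S,6R)-6-{6-[(1R)-1-hydroxy-2,2-dimethyl-6-methylidenecyclohexyl]-4-methylidenehexyl}-6-methyl-1,2-dioxan-3-yl]propan-1-ol
Product: 37 (2R)-2-[(3S,6R)-6-{6-[(1R)-1-hydroxy-2,2-dimethyl-6-methylidenecyclohexyl]-4-methylidenehexyl}-6-methyl-1,2-dioxan-3-yl]propanoic acid, via aldehyde 36 (not isolated)
Conditions: TEMPO (20 mol %), PhI(OAc)2 (2.5 equiv), MeCN/pH 7 buffer, rt
Reagents that add atoms: water, O
Why: Oxoammonium-mediated oxidation (TEMPO/PhI(OAc)2) takes only the primary alcohol through the aldehyde hydrate to the acid; the tertiary C13 alcohol cannot be oxidised, and the near-neutral medium should preserve C2 (the descriptor changes from S to R by priority only).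

Step 23
Reactants: 37 (2R)-2-[(3S,6R)-6-{6-[(1R)-1-hydroxy-2,2-dimethyl-6-methylidenecyclohexyl]-4-methylidenehexyl}-6-methyl-1,2-dioxan-3-yl]propanoic acid
Product: 38 methyl (2R)-2-[(3S,6R)-6-{6-[(1R)-1-hydroxy-2,2-dimethyl-6-methylidenecyclohexyl]-4-methylidenehexyl}-6-methyl-1,2-dioxan-3-yl]propanoate (CNP0185522.3)
Conditions: Me3SiCHN2, toluene/MeOH, 0 °C
Reagents that add atoms: (trimethylsilyl)diazomethane, C[Si](C)(C)C=[N+]=[N-]
Why: Esterification with the diazoalkane runs by protonation and O-alkylation without added base, so neither C2 nor the β-peroxy ester should be disturbed.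

Compound list
1 | 5-chloropent-1-yne | C#CCCCCl | starting material
2 | 5-iodopent-1-yne | C#CCCCI | intermediate
3 | methyl isobutyrate | COC(=O)C(C)C | starting material
4 | lithium enolate of methyl isobutyrate | COC(O[Li])=C(C)C | intermediate
5 | methyl 2,2-dimethylhept-6-ynoate | C#CCCCC(C)(C)C(=O)OC | intermediate
6 | 2,2-dimethylhept-6-ynal | C#CCCCC(C)(C)C=O | intermediate
7 | 2-(2-bromoethyl)-2-methyl-1,3-dioxolane | CC1(CCBr)OCCO1 | starting material
8 | [2-(2-methyl-1,3-dioxolan-2-yl)ethyl]magnesium bromide | CC1(CC[Mg]Br)OCCO1 | intermediate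
9 | 4,4-dimethyl-1-(2-methyl-1,3-dioxolan-2-yl)non-8-yn-3-ol (racemic) | C#CCCCC(C)(C)C(O)CCC1(C)OCCO1 | intermediate
10 | 4,4-dimethyl-1-(2-methyl-1,3-dioxolan-2-yl)non-8-yn-3-one | C#CCCCC(C)(C)C(=O)CCC1(C)OCCO1 | intermediate
11 | triethylsilane | CC[SiH](CC)CC | starting material
12 | triethyl({(1R)-2,2-dimethyl-6-methylidene-1-[2-(2-methyl-1,3-dioxolan-2-yl)ethyl]cyclohexyl}oxy)silane | CC1(CC[C@]2(O[Si](CC)(CC)CC)C(=C)CCCC2(C)C)OCCO1 | intermediate
13 | 4-[(1R)-2,2-dimethyl-6-methylidene-1-(triethylsilyloxy)cyclohexyl]butan-2-one | CC(=O)CC[C@]1(O[Si](CC)(CC)CC)C(=C)CCCC1(C)C | intermediate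
14 | terminal lithium enolate of 13 | C=C(O[Li])CC[C@]1(O[Si](CC)(CC)CC)C(=C)CCCC1(C)C | intermediate
15 | 4-[(1R)-2,2-dimethyl-6-methylidene-1-(triethylsilyloxy)cyclohexyl]but-1-en-2-yl trifluoromethanesulfonate | C=C(OS(=O)(=O)C(F)(F)F)CC[C@]1(O[Si](CC)(CC)CC)C(=C)CCCC1(C)C | intermediate
16 | (R)-(−)-linalool | C=C[C@](C)(O)CCC=C(C)C | starting material
17 | 9-[(3S)-3-hydroxy-3,7-dimethyloct-6-en-1-yl]-9-borabicyclo[3.3.1]nonane | B1(CC[C@](C)(O)CCC=C(C)C)C2CCCC1CCC2 | intermediate
18 | (3R)-3,7-dimethyloct-6-ene-1,3-diol | OCC[C@](C)(O)CCC=C(C)C | intermediate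
19 | (3R)-3-hydroxy-3,7-dimethyloct-6-en-1-yl 4-methylbenzenesulfonate | Cc1ccc(cc1)S(=O)(=O)OCC[C@](C)(O)CCC=C(C)C | intermediate
20 | (2R)-2-methyl-2-(4-methylpent-3-en-1-yl)oxetane | CC(C)=CCC[C@]1(C)CCO1 | intermediate
21 | 3,3-dimethyl-5-{2-[(2R)-2-methyloxetan-2-yl]ethyl}-1,2,4-trioxolane | CC1(C)OOC(CC[C@]2(C)CCO2)O1 | intermediate
22 | 3-[(2R)-2-methyloxetan-2-yl]propanal | O=CCC[C@]1(C)CCO1 | intermediate
23 | diisopinocampheylborinate of 24 | C=C[C@H](C)[C@H](OB([C@@H]1C[C@@H]2C[C@H]([C@H]1C)C2(C)C)[C@@H]1C[C@@H]2C[C@H]([C@H]1C)C2(C)C)CC[C@]1(C)CCO1 | intermediate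
24 | (3S,4R)-3-methyl-6-[(2R)-2-methyloxetan-2-yl]hex-1-en-4-ol | C=C[C@H](C)[C@H](O)CC[C@]1(C)CCO1 | intermediate
25 | (2R,3R)-3-hydroxy-2-methyl-5-[(2R)-2-methyloxetan-2-yl]pentanal | O=C[C@H](C)[C@H](O)CC[C@]1(C)CCO1 | intermediate
26 | (2S,3R)-2-methyl-5-[(2R)-2-methyloxetan-2-yl]pentane-1,3-diol | OC[C@H](C)[C@H](O)CC[C@]1(C)CCO1 | intermediate
27 | (2S,3R)-1-[(tert-butyldiphenylsilyl)oxy]-2-methyl-5-[(2R)-2-methyloxetan-2-yl]pentan-3-ol | CC(C)(C)[Si](c1ccccc1)(c1ccccc1)OC[C@H](C)[C@H](O)CC[C@]1(C)CCO1 | intermediate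
28 | (2S,3R)-1-[(tert-butyldiphenylsilyl)oxy]-2-methyl-5-[(2R)-2-methyloxetan-2-yl]pentan-3-yl methanesulfonate | CC(C)(C)[Si](c1ccccc1)(c1ccccc1)OC[C@H](C)[C@H](OS(C)(=O)=O)CC[C@]1(C)CCO1 | intermediate
29 | (2S,3R,6S)-1-[(tert-butyldiphenylsilyl)oxy]-6-hydroperoxy-8-hydroxy-2,6-dimethyloctan-3-yl methanesulfonate | CC(C)(C)[Si](c1ccccc1)(c1ccccc1)OC[C@H](C)[C@H](OS(C)(=O)=O)CC[C@@](OO)(C)CCO | intermediate
30 | 2-[(3S,6S)-6-{(2S)-1-[(tert-butyldiphenylsilyl)oxy]propan-2-yl}-3-methyl-1,2-dioxan-3-yl]ethan-1-ol | OCC[C@]1(C)CC[C@@H]([C@@H](C)CO[Si](c2ccccc2)(c2ccccc2)C(C)(C)C)OO1 | intermediate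
31 | 2-[(3S,6S)-6-{(2S)-1-[(tert-butyldiphenylsilyl)oxy]propan-2-yl}-3-methyl-1,2-dioxan-3-yl]acetaldehyde | O=CC[C@]1(C)CC[C@@H]([C@@H](C)CO[Si](c2ccccc2)(c2ccccc2)C(C)(C)C)OO1 | intermediate
32 | tert-butyl{(2S)-2-[(3S,6S)-6-methyl-6-(prop-2-en-1-yl)-1,2-dioxan-3-yl]propoxy}diphenylsilane | C=CC[C@]1(C)CC[C@@H]([C@@H](C)CO[Si](c2ccccc2)(c2ccccc2)C(C)(C)C)OO1 | intermediate
33 | C9 B-alkyl-9-BBN derived from 32 | B1(CCC[C@]2(C)CC[C@@H]([C@@H](C)CO[Si](c3ccccc3)(c3ccccc3)C(C)(C)C)OO2)C2CCCC1CCC2 | intermediate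
34 | tert-butyl{(2S)-2-[(3S,6R)-6-{6-[(1R)-2,2-dimethyl-6-methylidene-1-(triethylsilyloxy)cyclohexyl]-4-methylidenehexyl}-6-methyl-1,2-dioxan-3-yl]propoxy}diphenylsilane | C=C(CCC[C@]1(C)CC[C@@H]([C@@H](C)CO[Si](c2ccccc2)(c2ccccc2)C(C)(C)C)OO1)CC[C@]1(O[Si](CC)(CC)CC)C(=C)CCCC1(C)C | intermediate
35 | (2S)-2-[(3S,6R)-6-{6-[(1R)-1-hydroxy-2,2-dimethyl-6-methylidenecyclohexyl]-4-methylidenehexyl}-6-methyl-1,2-dioxan-3-yl]propan-1-ol | C=C(CCC[C@]1(C)CC[C@@H]([C@@H](C)CO)OO1)CC[C@]1(O)C(=C)CCCC1(C)C | intermediate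
36 | (2R)-2-[(3S,6R)-6-{6-[(1R)-1-hydroxy-2,2-dimethyl-6-methylidenecyclohexyl]-4-methylidenehexyl}-6-methyl-1,2-dioxan-3-yl]propanal | C=C(CCC[C@]1(C)CC[C@@H]([C@@H](C)C=O)OO1)CC[C@]1(O)C(=C)CCCC1(C)C | intermediate
37 | (2R)-2-[(3S,6R)-6-{6-[(1R)-1-hydroxy-2,2-dimethyl-6-methylidenecyclohexyl]-4-methylidenehexyl}-6-methyl-1,2-dioxan-3-yl]propanoic acid | C=C(CCC[C@]1(C)CC[C@@H]([C@@H](C)C(=O)O)OO1)CC[C@]1(O)C(=C)CCCC1(C)C | intermediate
38 | methyl (2R)-2-[(3S,6R)-6-{6-[(1R)-1-hydroxy-2,2-dimethyl-6-methylidenecyclohexyl]-4-methylidenehexyl}-6-methyl-1,2-dioxan-3-yl]propanoate | C=C(CCC[C@]1(C)CC[C@@H]([C@@H](C)C(=O)OC)OO1)CC[C@]1(O)C(=C)CCCC1(C)C | target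

Total step count: 23. Longest linear sequence: 15 steps (steps 9–23, from 16). The other branch runs 12 steps (steps 1–8 and 20–23).

Steps most likely to fail

Step 6. Oligomerisation or hydrosilylation of the terminal alkyne may outrun oxidative cyclisation onto the crowded ketone, or the ligand may discriminate the two carbonyl faces poorly. The fallback sets out from 10 and comes back at 12. The same C13–C14 bond is made by a known ketyl–alkyne radical cyclisation. Samarium diiodide (SmI2) with HMPA and t-BuOH in THF should convert 10, by 6-exo-dig attack of the ketyl on the alkyne, into racemic 2,2-dimethyl-6-methylidene-1-[2-(2-methyl-1,3-dioxolan-2-yl)ethyl]cyclohexan-1-ol F1. Preparative chromatography on a chiral stationary phase separates the (1R)-alcohol F2 from the unwanted (1S)-alcohol F3. Et3SiOTf with 2,6-lutidine then silylates F2 to 12.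

Step 16. Partial ionisation at C6 before H2O2 attacks would erode the configuration, and the acid could also loosen the silyl ether. The fallback sets out from 28 and comes back at 30, and it reverses the order of the two C–O bond formations. Displacement of the mesylate by H2O2/KOH in MeOH (SN2, inversion at C3, oxetane inert to base) should give tert-butyl({(2S,3S)-3-hydroperoxy-2-methyl-5-[(2R)-2-methyloxetan-2-yl]pentyl}oxy)diphenylsilane F4. A catalytic amount of Me3SiOTf or camphorsulfonic acid in CH2Cl2 then lets this hydroperoxide open the oxetane from within. This is a 6-exo attack at C6 with inversion, whose intramolecularity should allow milder acid and tighter backside delivery, and it gives 30 directly.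

Step 20. The O–O bond may be cleaved by zerovalent palladium, by the arsine or phosphine, or by the borane, or the base may trigger Kornblum–DeLaMare fragmentation. The fallback sets out from 13 and 30, comes back at 34, and uses neither palladium nor boron (steps 8, 18 and 19 are then not needed). Me2NNH2 converts 13 into its N,N-dimethylhydrazone F5. I2, PPh3 and imidazole convert 30 into tert-butyl{(2S)-2-[(3S,6S)-6-(2-iodoethyl)-6-methyl-1,2-dioxan-3-yl]propoxy}diphenylsilane F6. Deprotonation of F5 at its methyl group with LiN(i-Pr)2 and alkylation with F6 at −78 → 0 °C forms C8–C9 and gives the chain-extended hydrazone F7. Two-phase aqueous oxalic acid/Et2O liberates the C10 ketone F8. Wittig methylenation (MePPh3Br, KN(SiMe3)2, THF) then installs the C10 methylene and gives 34.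

Further compounds
F1 | step 6 | racemic 2,2-dimethyl-6-methylidene-1-[2-(2-methyl-1,3-dioxolan-2-yl)ethyl]cyclohexan-1-ol | CC1(CCC2(O)C(=C)CCCC2(C)C)OCCO1
F2 | step 6 | (1R)-2,2-dimethyl-6-methylidene-1-[2-(2-methyl-1,3-dioxolan-2-yl)ethyl]cyclohexan-1-ol | CC1(CC[C@]2(O)C(=C)CCCC2(C)C)OCCO1
F3 | step 6 | (1S)-2,2-dimethyl-6-methylidene-1-[2-(2-methyl-1,3-dioxolan-2-yl)ethyl]cyclohexan-1-ol | CC1(CC[C@@]2(O)C(=C)CCCC2(C)C)OCCO1
F4 | step 16 | tert-butyl({(2S,3S)-3-hydroperoxy-2-methyl-5-[(2R)-2-methyloxetan-2-yl]pentyl}oxy)diphenylsilane | CC(C)(C)[Si](c1ccccc1)(c1ccccc1)OC[C@H](C)[C@@H](OO)CC[C@]1(C)CCO1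
F5 | step 20 | N,N-dimethylhydrazone of 13 | CN(C)N=C(C)CC[C@]1(O[Si](CC)(CC)CC)C(=C)CCCC1(C)C
F6 | step 20 | tert-butyl{(2S)-2-[(3S,6S)-6-(2-iodoethyl)-6-methyl-1,2-dioxan-3-yl]propoxy}diphenylsilane | ICC[C@]1(C)CC[C@@H]([C@@H](C)CO[Si](c2ccccc2)(c2ccccc2)C(C)(C)C)OO1
F7 | step 20 | N,N-dimethylhydrazone of the C10 ketone (2S,3S,6R,13R) | CN(C)N=C(CCC[C@]1(C)CC[C@@H]([C@@H](C)CO[Si](c2ccccc2)(c2ccccc2)C(C)(C)C)OO1)CC[C@]1(O[Si](CC)(CC)CC)C(=C)CCCC1(C)C
F8 | step 20 | C10 ketone (2S,3S,6R,13R), the 10-oxo analogue of 34 | O=C(CCC[C@]1(C)CC[C@@H]([C@@H](C)CO[Si](c2ccccc2)(c2ccccc2)C(C)(C)C)OO1)CC[C@]1(O[Si](CC)(CC)CC)C(=C)CCCC1(C)C
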